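**Retrosynthetic overview**
1. Feature: the spiro carbon is C2 of the 4,6-dioxygenated benzofuran-3(2H)-one ring and also C3′ of the 2′-aryl-2′,3′-dihydrofuran ring fused to flavan C7–C8. It bears ring oxygen O1, adjoins ketone C3 and is bonded to the central-ring carbon flavan C8. This is the pattern left when the C2=C3 bond of a 2,3-fused benzofuran is epoxidised and the C3 aryl substituent shifts to C2.
2. Key disconnection: C2–C8 back to C3–C8, so 23 ⇒ epoxide 22 ⇒ 2-aryl-2H-chromene 21 fused at C3–C4 to the benzofuran (pyran → dihydrofuran contraction). Only deprotection follows (mesylates, then benzyl ethers).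
3. 21 ⇒ chromene acetal 18 + aryl boronate 20. This catalyst-controlled C–aryl bond sets chromene C2 late. A 3-haloflavanone/aryloxylation/acid-cyclodehydration path is avoided, because base gives the flavone and racemises C2 by retro-oxa-Michael opening.
4. 18 ⇒ biaryl aldehyde 15 ⇒ 8-bromoflavan 9 + 3-chloro-2-formylbenzofuran 12 (Negishi, furan C3–flavan C8). 9 ⇒ aldehyde 3 + acetophenone 4, so that the carbonyl sits next to ring B, where flavan C2 needs it (transfer hydrogenation, Mitsunobu inversion).
5. Ring order: flavan pyran (step 6) → furan ring brought in with 10 and aromatised (step 9) → chromene pyran (step 11) → contraction to the dihydrofuran, the furan becoming the benzofuranone (step 14).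

Key step: step 14

Locants: "flavan" O1, C2–C8a for the chroman unit. "Furan" O1, C2, C3, C3a, C4–C7a for the ring-A benzofuran. "Chromene C2" is the sp3 carbon between flavan O7 and furan C2; it becomes dihydrofuran C2′.
Structural remark: in 17, 18 and 21 the ring-A C4 oxygen and flavan O1 face each other across a fjord (C4–C3a–C3–C8–C8a), so these tetracycles are helically twisted. Ring closure in step 11 is therefore driven through the aromatic pyrylium salt, and the strain adds driving force to step 14.
Assumption: the sense of induction of the tartaric-acid-derived catalyst on 18 cannot be predicted. Both antipodes are available from L- and D-tartaric acid, and the one giving chromene-2S is chosen in a pilot run; this can be read directly, because 2S and 2R are diastereomers here.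

**Step 1**
Reactants: 1 2,4,6-trihydroxybenzaldehyde
Product: 2 2,6-dihydroxy-4-(methoxymethoxy)benzaldehyde
Conditions: MOMCl (1.0 equiv), i-Pr2NEt (1.1 equiv), CH2Cl2/THF, 0 °C
Reagents that add atoms: chloromethyl methyl ether COCCl
Why: O-alkylation of the most acidic hydroxyl; the 4-OH is the only one not tied to the formyl group by a hydrogen bond, so one equivalent of reagent should go there.

**Step 2**
Reactants: 2 2,6-dihydroxy-4-(methoxymethoxy)benzaldehyde
Product: 3 2-(benzyloxy)-6-hydroxy-4-(methoxymethoxy)benzaldehyde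
Conditions: BnBr (1.05 equiv), K2CO3, DMF, rt
Reagents that add atoms: benzyl bromide BrCc1ccccc1
Why: Williamson etherification of one of two equivalent ortho hydroxyls; the remaining OH is then locked in the chelate with the aldehyde and resists a second alkylation.

**Step 3**
Reactants: 3 2-(benzyloxy)-6-hydroxy-4-(methoxymethoxy)benzaldehyde; 4 1-[4-(benzyloxy)phenyl]ethanone
Product: 5 (E)-3-[2-(benzyloxy)-6-hydroxy-4-(methoxymethoxy)phenyl]-1-[4-(benzyloxy)phenyl]prop-2-en-1-one
Conditions: KOH (aq 50 %), EtOH, rt; cold aq NH4Cl work-up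
Reagents that add atoms: none
Why: Claisen–Schmidt condensation places the carbonyl next to ring B (the future flavan C2); the neutral work-up avoids flavylium formation from the 2-hydroxy enone.

**Step 4**
Reactants: 5 the (E)-enone
Product: 6 3-[2-(benzyloxy)-6-hydroxy-4-(methoxymethoxy)phenyl]-1-[4-(benzyloxy)phenyl]propan-1-one
Conditions: H2 (1 atm), Pd/C, Ph2S (cat. poison), EtOAc, rt
Reagents that add atoms: none
Why: Chemoselective catalytic hydrogenation of the conjugated C=C; the sulfide-poisoned catalyst leaves benzyl ethers and the aryl ketone untouched.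

**Step 5**
Reactants: 6 the saturated ketone
Product: 7 (1R)-3-[2-(benzyloxy)-6-hydroxy-4-(methoxymethoxy)phenyl]-1-[4-(benzyloxy)phenyl]propan-1-ol
Conditions: RuCl[(R,R)-TsDPEN](p-cymene) (1 mol %), HCO2H/Et3N 5:2, 30 °C
Reagents that add atoms: none
Why: Noyori asymmetric transfer hydrogenation of an aryl alkyl ketone; the (R,R)-catalyst should give the (R)-benzylic alcohol as it does with acetophenone, and the phenol, MOM and benzyl ethers are inert.

**Step 6**
Reactants: 7 the (1R)-alcohol
Product: 8 (2S)-5-(benzyloxy)-2-[4-(benzyloxy)phenyl]-7-(methoxymethoxy)chromane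
Conditions: PPh3, DIAD, toluene, −10 → 0 °C
Reagents that add atoms: none
Why: Intramolecular Mitsunobu etherification (6-exo-tet SN2 by the phenol ortho to the chain) inverts the carbinol, R → flavan 2S; low temperature and toluene hold back ionisation of the p-alkoxybenzylic centre.

**Step 7**
Reactants: 8 the (2S)-flavan
Product: 9 (2S)-5-(benzyloxy)-2-[4-(benzyloxy)phenyl]-8-bromo-7-(methoxymethoxy)chromane
Conditions: NBS (1.0 equiv), CH2Cl2, −78 → −20 °C
Reagents that add atoms: N-bromosuccinimide O=C1CCC(=O)N1Br
Why: Electrophilic aromatic bromination; in 5,7-dialkoxyflavans C8, next to the tied-back ring oxygen, is less hindered than C6 between two free alkoxy groups, the selectivity known for per-O-benzylated flavan-3-ols.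

**Step 8**
Reactants: 10 4,6-dihydroxybenzofuran-3(2H)-one
Product: 11 3-oxo-2,3-dihydrobenzofuran-4,6-diyl dimethanesulfonate
Conditions: MsCl (2.3 equiv), pyridine, CH2Cl2, 0 °C
Reagents that add atoms: methanesulfonyl chloride CS(=O)(=O)Cl
Why: Sulfonylation of both phenols under a weak base that does not enolise the ketone; the mesylates are acid-, zinc- and Pd-stable electron-withdrawing groups that steer steps 9, 13 and 14.

**Step 9**
Reactants: 11 the bis-mesylate
Product: 12 3-chloro-2-formylbenzofuran-4,6-diyl dimethanesulfonate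
Conditions: POCl3 (3 equiv), DMF, 0 → 60 °C; aq NaOAc
Reagents that add atoms: N,N-dimethylformamide CN(C)C=O; phosphoryl chloride O=P(Cl)(Cl)Cl; water O
Why: Vilsmeier–Haack–Arnold chloroformylation of the enolisable ketone, known for benzofuran-3(2H)-ones, aromatises the furan; the deactivated ring A is not formylated.

**Step 10**
Reactants: 9 the 8-bromoflavan; 12 the 3-chloro-2-formylbenzofuran
Product: 15 3-[(2S)-5-(benzyloxy)-2-[4-(benzyloxy)phenyl]-7-(methoxymethoxy)chroman-8-yl]-2-formylbenzofuran-4,6-diyl dimethanesulfonate, via the 8-lithioflavan 13 (not isolated), via the 8-(chlorozincio)flavan 14 (not isolated)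
Conditions: n-BuLi, THF, −78 °C; ZnCl2, → rt; 12, Pd2(dba)3/RuPhos, THF, 40 °C
Reagents that add atoms: none
Why: Negishi coupling of a 2,6-dialkoxyarylzinc with an activated β-chloro-enal chloride; the dialkylbiarylphosphine catalyst is designed for tri- and tetra-ortho-substituted biaryls, and arylzincs tolerate the aldehyde and the mesylates.

**Step 11**
Reactants: 15 the biaryl aldehyde
Product: 18 the 2-ethoxy-2H-chromene acetal of the benzofuro[2,3-c]chromene (flavan 2S; both epimers at the acetal carbon), via the 7-hydroxy aldehyde 16 (not isolated), via the benzofuro[2,3-c]chromenylium chloride 17 (not isolated)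
Conditions: HCl (1.25 M in EtOH), CH2Cl2, 40 °C; then poured into cold Et3N/EtOH
Reagents that add atoms: ethanol CCO
Why: Acid cleaves the MOM ether and the o-hydroxyaryl enal, held cis by the furan, dehydrates to the aromatic benzopyrylium salt (flavylium-type condensation), which overcomes the fjord strain; basic ethanol then adds kinetically at pyrylium C2.

**Step 12**
Reactants: 19 [4-(benzyloxy)phenyl]boronic acid
Product: 20 diethyl [4-(benzyloxy)phenyl]boronate
Conditions: EtOH, toluene, azeotropic removal of water, 3 Å MS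
Reagents that add atoms: ethanol CCO
Why: Simple boronic acid esterification gives the exchangeable boronate that the next step needs.

**Step 13**
Reactants: 18 the chromene acetal; 20 the diethyl boronate
Product: 21 (chromene-2S,flavan-2S)-2-[4-(benzyloxy)phenyl]-2H-chromene fused at C3–C4 to the benzofuran (benzofuro[2,3-c]chromene) and carrying the flavan ring; flavan 5-OBn and 4′-OBn; ring-A 4,6-bis(mesylate)
Conditions: tartaric-acid mono-amide (α,β-dihydroxy acid, 10 mol %), Yb(OTf)3 (9 mol %), EtOAc, −20 °C
Reagents that add atoms: none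
Why: Catalytic enantioselective addition of aryl boronates to 2-alkoxy-2H-chromenes: the acid pair ionises 18 to the pyrylium ion and the chiral dioxaborolane "ate" complex delivers the aryl group to C2 (C4 is blocked by the furan), so the catalyst sets chromene C2 as S; the mesylates keep the cation electrophilic and keep the product C2–O bond from re-ionising.

**Step 14**
Reactants: 21 the benzofuro[2,3-c]chromene
Product: 23 tri-O-benzyl-4,6-di-O-mesyl daphnodorin C (spiro-S,C2′-S,flavan-2S), via the anti furan 2,3-epoxide 22 (not isolated)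
Conditions: DMDO (1.2 equiv, dried acetone solution), CH2Cl2, −78 → −40 °C; then ZnCl2 (0.2 equiv, Et2O), −78 → −20 °C
Reagents that add atoms: dimethyldioxirane CC1(C)OO1
Why: Proposed new method: DMDO epoxidises the only enol-ether π bond (furan C2=C3) to 22, ZnCl2 then cleaves the C2–O bond with help from O1 (acetal-like carbon, as in the Lewis-acid opening of glycal epoxides) and, as the zinc alkoxide on C3 folds down to the ketone, the trioxygenated central-ring carbon flavan C8 moves from furan C3 to furan C2 through a phenonium-like transition state, so the ketone oxygen is the oxidant's. The closest known reactions are the hydroxyindolenine → spiro-pseudoindoxyl rearrangement of 2,3-fused indoles, the Meinwald/semipinacol rearrangement of 2,3-dialkylbenzofuran epoxides to benzofuran-3(2H)-ones and the iodine(III)-induced 1,2-aryl shift that contracts flavanones to 2-aryl-2,3-dihydrobenzofurans, none of them shown on a chromene-fused 3-arylbenzofuran. The dihydrofuran ring arises by contraction of the pyran (a 1,2-shift with one new bond, C2–C8), not by a cyclisation, the furan survives as the benzofuranone ring, and C3a cannot migrate because that would give a four-membered ring. The spiro centre is set by chromene C2: its pseudo-axial aryl group blocks one face of C2=C3, the epoxide forms anti to it and C8 enters furan C2 anti to the leaving oxygen, which places the aryl group syn to O1 and anti to C3=O, that is (S) as in 25. The step needs C2–O rather than C3–O cleavage, although the latter is the usual mode of 3-arylbenzofuran epoxides and would lead by shift of chromene C2 to the isomeric spiro-lactone or to the o-quinone methide valence isomer. Three substrate features work against that: the mesylates sit ortho and para to C3a and switch ring A off as a donor to C3 while being only meta to the O1-bearing C7a; a planar C3 cation or quinone methide would force the C4 oxygen and flavan O1 back into the fjord contact; and C3–O opening is reversible while the aryl shift is not, so the far higher migratory aptitude of the trialkoxyaryl carbon over the oxygen-bearing sp3 carbon should decide.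

**Step 15**
Reactants: 23 the di-O-mesyl spiro ketone
Product: 24 5,4′,4‴-tri-O-benzyl daphnodorin C (ring-A 4,6-diol)
Conditions: LiOH·H2O (6 equiv), THF/H2O, 0 °C → rt; 1 M HCl to pH 5
Reagents that add atoms: none
Why: Base cleavage (E1cB/sulfene or hydroxide attack at sulfur) of aryl mesylates whose phenoxides are activated by the ortho/para ketone; the ketone has no α-hydrogen, both p-oxygenated aryl groups are still benzylated so no quinone-methide epimerisation of C2′ or flavan C2 is possible, and the alcohol-free medium avoids formation of an alkylating sulfonate ester.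

**Step 16**
Reactants: 24 tri-O-benzyl daphnodorin C
Product: 25 daphnodorin C
Conditions: H2 (1 atm), Pd(OH)2/C, THF/MeOH, rt
Reagents that add atoms: none
Why: Hydrogenolysis of three aryl benzyl ethers under the mild conditions used for benzylated flavans, which leave the cyclic benzylic C–O bonds, the aryl ketone and all three stereocentres untouched.

**Compound list**
1 | 2,4,6-trihydroxybenzaldehyde | O=Cc1c(O)cc(O)cc1O | starting material
2 | 2,6-dihydroxy-4-(methoxymethoxy)benzaldehyde | O=Cc1c(O)cc(OCOC)cc1O | intermediate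
3 | 2-(benzyloxy)-6-hydroxy-4-(methoxymethoxy)benzaldehyde | O=Cc1c(O)cc(OCOC)cc1OCc1ccccc1 | intermediate
4 | 1-[4-(benzyloxy)phenyl]ethanone | CC(=O)c1ccc(OCc2ccccc2)cc1 | starting material
5 | (E)-enone | O=C(/C=C/c1c(O)cc(OCOC)cc1OCc1ccccc1)c1ccc(OCc2ccccc2)cc1 | intermediate
6 | saturated ketone | O=C(CCc1c(O)cc(OCOC)cc1OCc1ccccc1)c1ccc(OCc2ccccc2)cc1 | intermediate
7 | (1R)-alcohol | O[C@H](CCc1c(O)cc(OCOC)cc1OCc1ccccc1)c1ccc(OCc2ccccc2)cc1 | intermediate
8 | (2S)-5-(benzyloxy)-2-[4-(benzyloxy)phenyl]-7-(methoxymethoxy)chromane | COCOc1cc(OCc2ccccc2)c2CC[C@@H](c3ccc(OCc4ccccc4)cc3)Oc2c1 | intermediate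
9 | (2S)-8-bromoflavan | COCOc1cc(OCc2ccccc2)c2CC[C@@H](c3ccc(OCc4ccccc4)cc3)Oc2c1Br | intermediate
10 | 4,6-dihydroxybenzofuran-3(2H)-one | O=C1COc2cc(O)cc(O)c12 | starting material
11 | 3-oxo-2,3-dihydrobenzofuran-4,6-diyl dimethanesulfonate | O=C1COc2cc(OS(C)(=O)=O)cc(OS(C)(=O)=O)c12 | intermediate
12 | 3-chloro-2-formylbenzofuran-4,6-diyl dimethanesulfonate | O=Cc1oc2cc(OS(C)(=O)=O)cc(OS(C)(=O)=O)c2c1Cl | intermediate
13 | 8-lithioflavan | COCOc1cc(OCc2ccccc2)c2CC[C@@H](c3ccc(OCc4ccccc4)cc3)Oc2c1[Li] | intermediate
14 | 8-(chlorozincio)flavan | COCOc1cc(OCc2ccccc2)c2CC[C@@H](c3ccc(OCc4ccccc4)cc3)Oc2c1[Zn]Cl | intermediate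
15 | biaryl aldehyde | O=Cc1oc2cc(OS(C)(=O)=O)cc(OS(C)(=O)=O)c2c1-c1c(OCOC)cc(OCc2ccccc2)c2CC[C@@H](c3ccc(OCc4ccccc4)cc3)Oc12 | intermediate
16 | 7-hydroxy aldehyde | O=Cc1oc2cc(OS(C)(=O)=O)cc(OS(C)(=O)=O)c2c1-c1c(O)cc(OCc2ccccc2)c2CC[C@@H](c3ccc(OCc4ccccc4)cc3)Oc12 | intermediate
17 | benzofuro[2,3-c]chromenylium chloride | [Cl-].C1=[O+]c2cc(OCc3ccccc3)c3CC[C@@H](c4ccc(OCc5ccccc5)cc4)Oc3c2-c2c1oc1cc(OS(C)(=O)=O)cc(OS(C)(=O)=O)c21 | intermediate
18 | 2-ethoxy-2H-chromene acetal (epimers at the acetal carbon) | CCOC1Oc2cc(OCc3ccccc3)c3CC[C@@H](c4ccc(OCc5ccccc5)cc4)Oc3c2-c2c1oc1cc(OS(C)(=O)=O)cc(OS(C)(=O)=O)c21 | intermediate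
19 | [4-(benzyloxy)phenyl]boronic acid | OB(O)c1ccc(OCc2ccccc2)cc1 | starting material
20 | diethyl [4-(benzyloxy)phenyl]boronate | CCOB(OCC)c1ccc(OCc2ccccc2)cc1 | intermediate
21 | key-step precursor, benzofuro[2,3-c]chromene (chromene 2S, flavan 2S) | c1ccccc1COc1ccc(cc1)[C@@H]1Oc2cc(OCc3ccccc3)c3CC[C@@H](c4ccc(OCc5ccccc5)cc4)Oc3c2-c2c1oc1cc(OS(C)(=O)=O)cc(OS(C)(=O)=O)c21 | intermediate
22 | anti furan 2,3-epoxide (epoxide oxygen anti to the chromene aryl group) | c1ccccc1COc1ccc(cc1)[C@@H]1Oc2cc(OCc3ccccc3)c3CC[C@@H](c4ccc(OCc5ccccc5)cc4)Oc3c2[C@]2(O3)c4c(OS(C)(=O)=O)cc(OS(C)(=O)=O)cc4O[C@]123 | intermediate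
23 | key-step product, tri-O-benzyl-4,6-di-O-mesyl daphnodorin C | O=C1c2c(OS(C)(=O)=O)cc(OS(C)(=O)=O)cc2O[C@]12c1c(cc(OCc3ccccc3)c3c1O[C@H](c1ccc(OCc4ccccc4)cc1)CC3)O[C@H]2c1ccc(OCc3ccccc3)cc1 | intermediate
24 | tri-O-benzyl daphnodorin C | O=C1c2c(O)cc(O)cc2O[C@]12c1c(cc(OCc3ccccc3)c3c1O[C@H](c1ccc(OCc4ccccc4)cc1)CC3)O[C@H]2c1ccc(OCc3ccccc3)cc1 | intermediate
25 | daphnodorin C | O=C1c2c(O)cc(O)cc2O[C@]12c1c(cc(O)c3c1O[C@H](c1ccc(O)cc1)CC3)O[C@H]2c1ccc(O)cc1 | target

Total step count: 16. Longest linear sequence: 13 (steps 1–7, 10, 11, 13–16).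

**Steps most likely to fail**

**Risk 1 (step 14).** The epoxide may ionise at the doubly benzylic furan C3 instead of C2. Shift of chromene C2 or valence isomerisation to the o-quinone methide would follow; in the latter the chromene C2–H becomes α to a ketone and can epimerise. Weak facial bias in the oxygen transfer is the second failure mode. The fallback uses known chemistry and makes the same C2–C8 bond by a cyclisation on a substrate whose C3 is already the ketone. It sets out from 8 and 11 and returns at 23.

MOM cleavage of 8 (HCl, MeOH) gives (2S)-5-(benzyloxy)-2-[4-(benzyloxy)phenyl]chroman-7-ol F1. Aldol condensation of 11 with commercial 4-(benzyloxy)benzaldehyde on neutral alumina gives the (Z)-aurone F2. DMDO converts it into the racemic aurone spiro-epoxide F3, a known reaction of aurones. The caesium phenoxide of F1 opens F3 at the benzylic carbon (SN2) to the 2-hydroxybenzofuran-3(2H)-one ether F4. BF3·OEt2 then ionises the hemiketal to the O1-stabilised cation, which flavan C8 (the position that also takes up bromine in step 7) attacks in an intramolecular Friedel–Crafts alkylation. The aryl group is expected to end syn to the smaller O1. Because the flavan centre is fixed, 23 and the (spiro R, C2′ R) isomer F5 are diastereomers and are separated by chromatography.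

**Risk 2 (step 13).** The twisted acetal may ionise slowly, the catalyst may discriminate poorly between the faces of a tetracyclic cation, and reversible C2–O heterolysis under the Lewis acid may erode the new centre. The fallback sets out from 12, 19 and 9 and returns at 21. It also by-passes the hindered coupling of step 10 and the ring closure of step 11.

Palladium-catalysed reduction of the C–Cl bond of 12 with sodium formate gives 2-formylbenzofuran-4,6-diyl dimethanesulfonate F6. Catalytic enantioselective aryl transfer from 19 (boron–zinc exchange with Et2Zn, chiral amino alcohol) gives the (R)-diarylcarbinol F7. MOM cleavage of 9 (HCl, MeOH) gives the 8-bromo-7-hydroxyflavan F8. Mitsunobu etherification of F8 with F7 proceeds with inversion to the (S)-diarylmethyl aryl ether F9. Intramolecular palladium-catalysed direct arylation of furan C3–H by the C8 bromide (Pd(OAc)2, PCy3·HBF4, K2CO3, DMA) closes the pyran ring to 21.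

**Risk 3 (step 6).** The p-benzyloxybenzylic oxyphosphonium salt may ionise in part before the phenol attacks, which lowers the enantiopurity at flavan C2. The fallback sets out from 6 and returns at 8.

Cyclodehydration of 6 (PPTS, toluene, water separator) gives the 2-aryl-4H-chromene F10. Iridium–phosphinooxazoline-catalysed asymmetric hydrogenation of its enol-ether double bond then sets flavan C2 (S with the appropriate ligand antipode) without touching the benzyl ethers.

**Further compounds**
F1 | step 14 | (2S)-5-(benzyloxy)-2-[4-(benzyloxy)phenyl]chroman-7-ol | Oc1cc(OCc2ccccc2)c2CC[C@@H](c3ccc(OCc4ccccc4)cc3)Oc2c1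
F2 | step 14 | (Z)-2-[4-(benzyloxy)benzylidene]-3-oxo-2,3-dihydrobenzofuran-4,6-diyl dimethanesulfonate | O=C1/C(=C/c2ccc(OCc3ccccc3)cc2)Oc2cc(OS(C)(=O)=O)cc(OS(C)(=O)=O)c12
F3 | step 14 | aurone spiro-epoxide (racemic) | O=C1c2c(OS(C)(=O)=O)cc(OS(C)(=O)=O)cc2OC13OC3c1ccc(OCc2ccccc2)cc1
F4 | step 14 | 2-hydroxybenzofuran-3(2H)-one ether (epimers at the two new centres) | O=C1c2c(OS(C)(=O)=O)cc(OS(C)(=O)=O)cc2OC1(O)C(Oc1cc(OCc2ccccc2)c2CC[C@@H](c3ccc(OCc4ccccc4)cc3)Oc2c1)c1ccc(OCc2ccccc2)cc1
F5 | step 14 | (spiro R, C2′ R, flavan 2S) isomer of 23 | O=C1c2c(OS(C)(=O)=O)cc(OS(C)(=O)=O)cc2O[C@@]12c1c(cc(OCc3ccccc3)c3c1O[C@H](c1ccc(OCc4ccccc4)cc1)CC3)O[C@@H]2c1ccc(OCc3ccccc3)cc1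
F6 | step 13 | 2-formylbenzofuran-4,6-diyl dimethanesulfonate | O=Cc1cc2c(OS(C)(=O)=O)cc(OS(C)(=O)=O)cc2o1
F7 | step 13 | (R)-diarylcarbinol | O[C@H](c1ccc(OCc2ccccc2)cc1)c1cc2c(OS(C)(=O)=O)cc(OS(C)(=O)=O)cc2o1
F8 | step 13 | (2S)-8-bromo-7-hydroxyflavan | Oc1cc(OCc2ccccc2)c2CC[C@@H](c3ccc(OCc4ccccc4)cc3)Oc2c1Br
F9 | step 13 | (S)-diarylmethyl aryl ether | c1ccccc1COc1ccc(cc1)[C@@H](c1cc2c(OS(C)(=O)=O)cc(OS(C)(=O)=O)cc2o1)Oc1cc(OCc2ccccc2)c2CC[C@@H](c3ccc(OCc4ccccc4)cc3)Oc2c1Br
F10 | step 6 | 5-(benzyloxy)-2-[4-(benzyloxy)phenyl]-7-(methoxymethoxy)-4H-chromene | COCOc1cc(OCc2ccccc2)c2CC=C(c3ccc(OCc4ccccc4)cc3)Oc2c1
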